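**Retrosynthetic overview**
- Isoanhydroicaritin ⇐ its 5-O-prenyl isomer (3,4'-dihydroxy-7-methoxy-5-prenyloxyflavone) by para-Claisen–Cope transfer of the prenyl group from O5 to C8. The pyranone ring is already closed at that point, so C8 is the only para position.
- The 5-O-prenyl flavonol ⇐ 2'-hydroxy-6'-prenyloxychalcone by the key step: one-pot closure of the O1–C2 ring bond and installation of the C3–O bond with nitrosobenzene as the O donor (new cascade).
- The chalcone ⇐ 2-hydroxy-4-methoxy-6-prenyloxyacetophenone + 4-hydroxybenzaldehyde (Claisen–Schmidt).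
- The acetophenone ⇐ symmetric 2',6'-dihydroxy-4'-methoxyacetophenone + prenyl bromide (mono-O-alkylation).
- Ring order: rings A and B are bought; the pyranone ring C is formed in step 3.

Assumption: the target has no stereocentre, so there is no enantiomer to control; the only stereo-element in the route is the E-alkene of the chalcone.
Assumption: 2',6'-dihydroxy-4'-methoxyacetophenone is taken as a purchasable starting material.

**Step 1**
Reactants: 1 2',6'-dihydroxy-4'-methoxyacetophenone; 2 prenyl bromide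
Product: 3 1-[2-hydroxy-4-methoxy-6-(3-methylbut-2-en-1-yloxy)phenyl]ethan-1-one
Conditions: 2 (1.05 equiv), K2CO3 (1.2 equiv), acetone, reflux, 6 h
Reagents that add atoms: none
Why: Williamson ether synthesis; the two OH groups of 1 are equivalent by symmetry, so only one mono-ether exists, and the remaining OH is tied up in a strong hydrogen bond to the C=O, which slows a second alkylation.

**Step 2**
Reactants: 3 1-[2-hydroxy-4-methoxy-6-(3-methylbut-2-en-1-yloxy)phenyl]ethan-1-one; 4 4-hydroxybenzaldehyde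
Product: 6 (E)-1-[2-hydroxy-4-methoxy-6-(3-methylbut-2-en-1-yloxy)phenyl]-3-(4-hydroxyphenyl)prop-2-en-1-one, via aldol adduct 5 (not isolated)
Conditions: 4 (1.2 equiv), 50% aq KOH (10 equiv), EtOH, 0 °C to rt, 48 h; then 1 M HCl to pH 4
Reagents that add atoms: none
Why: Claisen–Schmidt condensation; E1cB dehydration of aldol 5 gives the E-enone, the aryl prenyl ether is stable to hydroxide, and any flavanone 7 formed alongside is simply the next intermediate of step 3.

**Step 3**
Reactants: 6 (E)-1-[2-hydroxy-4-methoxy-6-(3-methylbut-2-en-1-yloxy)phenyl]-3-(4-hydroxyphenyl)prop-2-en-1-one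
Product: 10 3-hydroxy-2-(4-hydroxyphenyl)-7-methoxy-5-(3-methylbut-2-en-1-yloxy)-4H-chromen-4-one, via flavanone 7 (not isolated), via 3-anilinooxyflavanone 8 (not isolated), via chromane-3,4-dione 9 (not isolated)
Conditions: DL-proline (30 mol%), DMSO, 60 °C, 6 h; then PhNO (1.3 equiv, syringe pump over 4 h), 25 °C; then Et3N (2 equiv), 50 °C, 2 h; N2
Reagents that add atoms: nitrosobenzene, O=Nc1ccccc1
Why: Proposed new method: an aminocatalytic oxa-Michael / O-nitroso-aldol / N–O-elimination cascade. Proline converts 6 (and flavanone 7, with which it equilibrates) into the ring-closed flavanone enamine by 6-endo oxa-Michael addition of the 2'-OH to the iminium ion, which forms the O1–C2 ring bond; the proline CO2H hydrogen-bonds the nitroso nitrogen so the enamine carbon attacks the nitroso oxygen, which forms the C3–O bond and gives 8; Et3N then removes the acidic C3–H while the weak N–O bond breaks (Kornblum–DeLaMare-type E1cB) to give dione 9 and aniline, and 9 enolises to the aromatic pyranone 10. Only the ring-closed enamine is nucleophilic, so the 5-exo aurone channel of peroxide methods has no counterpart here, and PhNO (reduced to PhNH2, 4 e–) is not an alkene epoxidant, so the prenyl ether survives. Closest known reaction types: proline-catalysed α-aminoxylation of ketones with nitrosobenzene, amine-catalysed chalcone–flavanone cyclisation and the Algar–Flynn–Oyamada reaction. The stereocentres of 7–9 become sp2, so none remains.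

**Step 4**
Reactants: 10 3-hydroxy-2-(4-hydroxyphenyl)-7-methoxy-5-(3-methylbut-2-en-1-yloxy)-4H-chromen-4-one
Product: 13 isoanhydroicaritin, via ortho-dienone 11 (not isolated), via para-dienone 12 (not isolated)
Conditions: Eu(fod)3 (15 mol%), NaHCO3 (solid), PhCl, 85 °C, 24 h
Reagents that add atoms: none
Why: Lewis-acid-catalysed para-Claisen–Cope rearrangement; Eu(III) bound at C4=O/O5 promotes the aromatic Claisen [3,3] shift to C6 (dienone 11), a Cope [3,3] shift carries the group on to C8 as a normal prenyl (dienone 12), and tautomerisation gives the chelated 5-OH; the closed pyranone ring makes C8 the only para terminus, and no stereocentre is formed.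

**Compound list**
1 | 2',6'-dihydroxy-4'-methoxyacetophenone, 1-(2,6-dihydroxy-4-methoxyphenyl)ethan-1-one | CC(=O)c1c(O)cc(OC)cc1O | starting material
2 | prenyl bromide, 1-bromo-3-methylbut-2-ene | CC(C)=CCBr | starting material
3 | 1-[2-hydroxy-4-methoxy-6-(3-methylbut-2-en-1-yloxy)phenyl]ethan-1-one | CC(=O)c1c(O)cc(OC)cc1OCC=C(C)C | intermediate
4 | 4-hydroxybenzaldehyde | O=Cc1ccc(O)cc1 | starting material
5 | 3-hydroxy-1-[2-hydroxy-4-methoxy-6-(3-methylbut-2-en-1-yloxy)phenyl]-3-(4-hydroxyphenyl)propan-1-one (aldol adduct, racemic) | COc1cc(O)c(C(=O)CC(O)c2ccc(O)cc2)c(OCC=C(C)C)c1 | intermediate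
6 | (E)-1-[2-hydroxy-4-methoxy-6-(3-methylbut-2-en-1-yloxy)phenyl]-3-(4-hydroxyphenyl)prop-2-en-1-one (chalcone) | COc1cc(O)c(C(=O)/C=C/c2ccc(O)cc2)c(OCC=C(C)C)c1 | intermediate
7 | 2-(4-hydroxyphenyl)-7-methoxy-5-(3-methylbut-2-en-1-yloxy)chroman-4-one (flavanone, racemic) | COc1cc(OCC=C(C)C)c2C(=O)CC(c3ccc(O)cc3)Oc2c1 | intermediate
8 | 2-(4-hydroxyphenyl)-7-methoxy-5-(3-methylbut-2-en-1-yloxy)-3-(phenylaminooxy)chroman-4-one (racemic, mixture of diastereomers) | COc1cc(OCC=C(C)C)c2C(=O)C(ONc3ccccc3)C(c3ccc(O)cc3)Oc2c1 | intermediate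
9 | 2-(4-hydroxyphenyl)-7-methoxy-5-(3-methylbut-2-en-1-yloxy)chromane-3,4-dione (racemic; keto tautomer of 10) | COc1cc(OCC=C(C)C)c2C(=O)C(=O)C(c3ccc(O)cc3)Oc2c1 | intermediate
10 | 3-hydroxy-2-(4-hydroxyphenyl)-7-methoxy-5-(3-methylbut-2-en-1-yloxy)-4H-chromen-4-one (5-O-prenyl flavonol) | COc1cc(OCC=C(C)C)c2c(=O)c(O)c(-c3ccc(O)cc3)oc2c1 | intermediate
11 | 3-hydroxy-2-(4-hydroxyphenyl)-7-methoxy-6-(2-methylbut-3-en-2-yl)-4H-chromene-4,5(6H)-dione (ortho-dienone, racemic) | COC1=CC2=C(C(=O)C1C(C)(C)C=C)C(=O)C(O)=C(O2)c1ccc(O)cc1 | intermediate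
12 | 3-hydroxy-2-(4-hydroxyphenyl)-7-methoxy-8-(3-methylbut-2-en-1-yl)-4H-chromene-4,5(8H)-dione (para-dienone, racemic; keto tautomer of 13) | COC1=CC(=O)C2=C(OC(c3ccc(O)cc3)=C(O)C2=O)C1CC=C(C)C | intermediate
13 | isoanhydroicaritin, 3,5-dihydroxy-2-(4-hydroxyphenyl)-7-methoxy-8-(3-methylbut-2-en-1-yl)-4H-chromen-4-one (achiral) | COc1cc(O)c2c(=O)c(O)c(-c3ccc(O)cc3)oc2c1CC=C(C)C | target

**Totals**
Total step count: 4. Longest linear sequence: 4 steps (1 → 3 → 6 → 10 → 13).

**Three steps most likely to fail**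

Step 3 (the proposed new cascade). Risks: slow iminium/enamine formation at the di-ortho-substituted aryl ketone, N- instead of O-attack on nitrosobenzene, a nitroso-ene reaction at the prenyl ether, or N–O cleavage stopping at the 3-hydroxyflavanone. Fallback with known chemistry: set out from chalcone 6 and run an Algar–Flynn–Oyamada oxidative cyclisation (30% H2O2, 2 M NaOH, MeOH/THF, 0 °C to rt). Alkaline hydroperoxide does not attack the prenyl ether. It gives the racemic trans-2-(4-hydroxyphenyl)-3-hydroxy-7-methoxy-5-(3-methylbut-2-en-1-yloxy)chroman-4-one F1, which is oxidised on in the same pot to flavonol 10, where the route is rejoined. The aurone by-product expected for a 6'-alkoxychalcone is removed by chromatography.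

Step 4 (Claisen–Cope on the unprotected flavonol). Risks: the 3-hydroxy-4-keto chelate and the free phenol may sequester Eu(III), and dienone 11 may tautomerise to the 6-(1,1-dimethylallyl) isomer instead of undergoing the Cope shift. Fallback: set out from 10 and switch to a protect–rearrange–deprotect sequence, the substrate type on which this rearrangement is established. Acetylation (Ac2O, pyridine, rt) gives 4-[3-acetoxy-7-methoxy-5-(3-methylbut-2-en-1-yloxy)-4-oxo-4H-chromen-2-yl]phenyl acetate F2. Eu(fod)3 (10 mol%) in CHCl3 at 60 °C then rearranges it through the diacetylated ortho-dienone F3 and the diacetylated para-dienone F4 to 4-[3-acetoxy-5-hydroxy-7-methoxy-8-(3-methylbut-2-en-1-yl)-4-oxo-4H-chromen-2-yl]phenyl acetate F5. Methanolysis (cat. K2CO3, MeOH, 0 °C) returns to the route at target 13.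

Step 2 (Claisen–Schmidt with an unprotected hydroxy-aldehyde). Risk: the phenoxide of 4 is a poor electrophile, so conversion may stall. Fallback: set out from 3 and condense it (KOH, EtOH, rt) with purchased, racemic 4-(tetrahydro-2H-pyran-2-yloxy)benzaldehyde F6. This passes through the THP-protected aldol adduct F7 to (E)-1-[2-hydroxy-4-methoxy-6-(3-methylbut-2-en-1-yloxy)phenyl]-3-[4-(tetrahydro-2H-pyran-2-yloxy)phenyl]prop-2-en-1-one F8. Mild acetal methanolysis (cat. PPTS, MeOH, 40 °C), which leaves the prenyl ether intact, returns to the route at chalcone 6.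

**Further compounds**
F1 | step 3 | trans-3-hydroxy-2-(4-hydroxyphenyl)-7-methoxy-5-(3-methylbut-2-en-1-yloxy)chroman-4-one (racemic; 2R,3R enantiomer drawn) | COc1cc(OCC=C(C)C)c2C(=O)[C@H](O)[C@@H](c3ccc(O)cc3)Oc2c1
F2 | step 4 | 4-[3-acetoxy-7-methoxy-5-(3-methylbut-2-en-1-yloxy)-4-oxo-4H-chromen-2-yl]phenyl acetate | COc1cc(OCC=C(C)C)c2c(=O)c(OC(C)=O)c(-c3ccc(OC(C)=O)cc3)oc2c1
F3 | step 4 | 3-acetoxy-2-(4-acetoxyphenyl)-7-methoxy-6-(2-methylbut-3-en-2-yl)-4H-chromene-4,5(6H)-dione (ortho-dienone, racemic, not isolated) | COC1=CC2=C(C(=O)C1C(C)(C)C=C)C(=O)C(OC(C)=O)=C(O2)c1ccc(OC(C)=O)cc1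
F4 | step 4 | 3-acetoxy-2-(4-acetoxyphenyl)-7-methoxy-8-(3-methylbut-2-en-1-yl)-4H-chromene-4,5(8H)-dione (para-dienone, racemic, not isolated) | COC1=CC(=O)C2=C(OC(c3ccc(OC(C)=O)cc3)=C(OC(C)=O)C2=O)C1CC=C(C)C
F5 | step 4 | 4-[3-acetoxy-5-hydroxy-7-methoxy-8-(3-methylbut-2-en-1-yl)-4-oxo-4H-chromen-2-yl]phenyl acetate | COc1cc(O)c2c(=O)c(OC(C)=O)c(-c3ccc(OC(C)=O)cc3)oc2c1CC=C(C)C
F6 | step 2 | 4-(tetrahydro-2H-pyran-2-yloxy)benzaldehyde (purchased reagent, racemic) | O=Cc1ccc(OC2CCCCO2)cc1
F7 | step 2 | 3-hydroxy-1-[2-hydroxy-4-methoxy-6-(3-methylbut-2-en-1-yloxy)phenyl]-3-[4-(tetrahydro-2H-pyran-2-yloxy)phenyl]propan-1-one (mixture of stereoisomers, not isolated) | COc1cc(O)c(C(=O)CC(O)c2ccc(OC3CCCCO3)cc2)c(OCC=C(C)C)c1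
F8 | step 2 | (E)-1-[2-hydroxy-4-methoxy-6-(3-methylbut-2-en-1-yloxy)phenyl]-3-[4-(tetrahydro-2H-pyran-2-yloxy)phenyl]prop-2-en-1-one (racemic at the acetal carbon) | COc1cc(O)c(C(=O)/C=C/c2ccc(OC3CCCCO3)cc2)c(OCC=C(C)C)c1
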